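**Retrosynthetic overview**

1. The strategy rests on C4 (aryl ketone on ring A), C3 (carrying ring B) and C2 (enolised aldehyde) of ring C: a 2-aryl-1,3-dicarbonyl unit, which is the ring-opened form of a 3,4-diarylisoxazole. Ring C is therefore traced back to isoxazole 22 by N–O cleavage, hydrolysis and O1–C2 closure.
2. Isoxazole 22 is cut at the C3–C4 bond (isoflavone numbering) and at the temporary O–C2 bond into the isolable nitrile oxide 20 (complete ring A) and the β-morpholinostyrene 15 (complete ring B with its fused pyran ring D and the prenyl group).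
3. Enamine 15 comes from aldehyde 9 by a one-carbon Horner–Wittig homologation that brings in the morpholine. Aldehyde 9 comes from 3,4-dihydroxybenzaldehyde by two successive O-alkylation/Claisen sequences with 3-chloro-3-methylbut-1-yne.
4. Ring order: ring A is bought; ring D is fused to ring B first; the isoxazole (masked ring C) follows by [3+2] cycloaddition; ring C is closed last.

Key step: step 12

Remark: paraformaldehyde is entered in the compound list as its monomer unit, and enamine 15 is assumed to be taken crude into step 12.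

**Route**

Step 1
Reactants: 1 3,4-dihydroxybenzaldehyde; 2 3-chloro-3-methylbut-1-yne
Product: 3 3-hydroxy-4-[(2-methylbut-3-yn-2-yl)oxy]benzaldehyde
Conditions: K2CO3 (1.05 equiv), KI (cat.), CuI (cat.), DMF, 60 °C, Ar
Reagents that add atoms: none
Why: The 4-OH, para to the formyl group, is the more acidic one, so one equivalent of carbonate should give the 4-phenoxide selectively, which is O-alkylated by the copper-activated tertiary propargyl chloride (Williamson-type propargyl etherification).

Step 2
Reactants: 3 3-hydroxy-4-[(2-methylbut-3-yn-2-yl)oxy]benzaldehyde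
Product: 5 8-hydroxy-2,2-dimethyl-2H-chromene-6-carbaldehyde, via allenyl phenol 4 (not isolated)
Conditions: N,N-diethylaniline, 180 °C, Ar
Reagents that add atoms: none
Why: Aromatic propargyl Claisen rearrangement can only end productively at the single free ortho carbon, giving allene 4, and a 1,5-hydrogen shift followed by oxa-6π electrocyclisation should close the 2,2-dimethylpyran ring D.

Step 3
Reactants: 5 8-hydroxy-2,2-dimethyl-2H-chromene-6-carbaldehyde; 2 3-chloro-3-methylbut-1-yne
Product: 6 2,2-dimethyl-8-[(2-methylbut-3-yn-2-yl)oxy]-2H-chromene-6-carbaldehyde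
Conditions: K2CO3, KI (cat.), CuI (cat.), DMF, 60 °C, Ar
Reagents that add atoms: none
Why: The same Williamson-type propargyl etherification is applied to the only remaining phenol, at a temperature well below that needed for a second propargyl Claisen rearrangement.

Step 4
Reactants: 6 2,2-dimethyl-8-[(2-methylbut-3-yn-2-yl)oxy]-2H-chromene-6-carbaldehyde
Product: 7 2,2-dimethyl-8-[(2-methylbut-3-en-2-yl)oxy]-2H-chromene-6-carbaldehyde
Conditions: H2 (1 atm, 1 equiv uptake), Pd on CaCO3 poisoned with Pb(OAc)2, quinoline, EtOAc, rt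
Reagents that add atoms: none
Why: Lindlar semihydrogenation should reduce the terminal alkyne much faster than the cis-disubstituted chromene alkene or the aldehyde, giving the 1,1-dimethylallyl ether.

Step 5
Reactants: 7 2,2-dimethyl-8-[(2-methylbut-3-en-2-yl)oxy]-2H-chromene-6-carbaldehyde
Product: 8 8-hydroxy-2,2-dimethyl-7-(3-methylbut-2-en-1-yl)-2H-chromene-6-carbaldehyde
Conditions: N,N-diethylaniline, 150 °C, Ar
Reagents that add atoms: none
Why: Aromatic Claisen rearrangement of the 1,1-dimethylallyl ether should deliver the allyl unit with inversion, as a normal prenyl group, to C7, the only unsubstituted ortho carbon, after which the dienone enolises to the phenol.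

Step 6
Reactants: 8 8-hydroxy-2,2-dimethyl-7-(3-methylbut-2-en-1-yl)-2H-chromene-6-carbaldehyde
Product: 9 8-(methoxymethoxy)-2,2-dimethyl-7-(3-methylbut-2-en-1-yl)-2H-chromene-6-carbaldehyde
Conditions: NaH, DMF, 0 °C; MOMCl, 0 °C → rt
Reagents that add atoms: chloromethyl methyl ether (MOMCl), COCCl
Why: O-Alkylation of the sodium phenoxide with the small, reactive chloromethyl ether (Williamson etherification) should mask the hindered phenol as an acetal that comes off with the ring A acetals in the last step.

Step 7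
Reactants: 10 morpholine; 11 paraformaldehyde; 12 diphenylphosphine oxide
Product: 13 4-[(diphenylphosphoryl)methyl]morpholine
Conditions: toluene, 80 °C
Reagents that add atoms: none
Why: Phospha-Mannich (Kabachnik–Fields-type) condensation: morpholine and formaldehyde form the iminium ion, to which the P–H bond of the secondary phosphine oxide adds.

Step 8
Reactants: 13 4-[(diphenylphosphoryl)methyl]morpholine; 9 8-(methoxymethoxy)-2,2-dimethyl-7-(3-methylbut-2-en-1-yl)-2H-chromene-6-carbaldehyde
Product: 15 4-{(E)-2-[8-(methoxymethoxy)-2,2-dimethyl-7-(3-methylbut-2-en-1-yl)-2H-chromen-6-yl]ethenyl}morpholine, via hydroxy phosphine oxide adduct 14 (not isolated)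
Conditions: 13, n-BuLi, THF, −78 °C; then 9, −78 → 0 °C; then KOt-Bu, 0 °C → rt; filtration and concentration under Ar
Reagents that add atoms: none
Why: Horner–Wittig olefination with an α-amino phosphine oxide: the lithiated reagent adds to the aldehyde and the potassium alkoxide of 14 expels diphenylphosphinate, which should give the conjugated E-enamine directly under basic, acid-free conditions, so the MOM ether is safe and no free arylacetaldehyde has to be handled.

Step 9
Reactants: 16 2,4,6-trihydroxybenzaldehyde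
Product: 17 2,4,6-tris(methoxymethoxy)benzaldehyde
Conditions: NaH (3.6 equiv), MOMCl (3.6 equiv), DMF/THF, 0 °C → rt
Reagents that add atoms: chloromethyl methyl ether (MOMCl), COCCl
Why: Full deprotonation with NaH breaks the chelation of the two ortho hydroxyls, so that all three phenoxide oxygens should be alkylated by the hard chloromethyl ether (Williamson etherification).

Step 10
Reactants: 17 2,4,6-tris(methoxymethoxy)benzaldehyde
Product: 18 (E)-2,4,6-tris(methoxymethoxy)benzaldehyde oxime
Conditions: NH2OH·HCl, NaOAc, EtOH/H2O, rt → 50 °C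
Reagents that add atoms: hydroxylamine (as hydrochloride), NO.Cl
Why: Oxime condensation in acetate buffer, mild enough for the MOM acetals, should give the E-aldoxime.

Step 11
Reactants: 18 (E)-2,4,6-tris(methoxymethoxy)benzaldehyde oxime
Product: 20 2,4,6-tris(methoxymethoxy)benzonitrile oxide, via hydroximoyl chloride 19 (not isolated)
Conditions: aqueous NaOCl, CH2Cl2, 0 °C; product kept cold and used promptly
Reagents that add atoms: none
Why: Hypochlorite chlorinates the oxime carbon to give 19, which loses HCl in the basic aqueous phase (the chlorination–dehydrochlorination route to nitrile oxides); the two ortho OMOM groups block furoxan dimerisation, so 20 should be isolable, and the basic medium spares the acetals.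

Step 12
Reactants: 20 2,4,6-tris(methoxymethoxy)benzonitrile oxide; 15 4-{(E)-2-[8-(methoxymethoxy)-2,2-dimethyl-7-(3-methylbut-2-en-1-yl)-2H-chromen-6-yl]ethenyl}morpholine
Product: 22 4-[8-(methoxymethoxy)-2,2-dimethyl-7-(3-methylbut-2-en-1-yl)-2H-chromen-6-yl]-3-[2,4,6-tris(methoxymethoxy)phenyl]-1,2-oxazole, via 5-morpholinoisoxazoline 21 (not isolated)
Conditions: 20 (1.2 equiv), toluene, rt, Ar; then AcOH (2 equiv), 50 °C
Reagents that add atoms: none
Why: Nitrile oxide 20 adds across the enamine C=C of 15 in a concerted but asynchronous Huisgen 1,3-dipolar cycloaddition, in which the electrophilic nitrile carbon bonds to the nucleophilic aryl-bearing β-carbon (the C3–C4 bond of the isoflavone) and the oxide oxygen bonds to the morpholine-bearing carbon (the future C2). This is the established nitrile oxide–enamine route to 4-substituted isoxazoles; the five-membered ring is closed intermolecularly in the [3+2] mode, and protonation of the aminal nitrogen of 21 by AcOH lets morpholine leave next to the acidic C4–H so that the ring aromatises. No stereocentre remains in the product: the two trans centres of 21, set by suprafacial addition to the E-alkene, are both removed in the elimination. The step needs regioselectivity, which the strong polarisation of the enamine supplies, and chemoselectivity over the prenyl and chromene alkenes, which are far poorer dipolarophiles than an enamine. The two ortho OMOM groups keep 20 from dimerising, and the acid is added only after 20 has been consumed, so that liberated morpholine cannot add to the dipole.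

Step 13
Reactants: 22 4-[8-(methoxymethoxy)-2,2-dimethyl-7-(3-methylbut-2-en-1-yl)-2H-chromen-6-yl]-3-[2,4,6-tris(methoxymethoxy)phenyl]-1,2-oxazole
Product: 23 (2Z)-3-amino-2-[8-(methoxymethoxy)-2,2-dimethyl-7-(3-methylbut-2-en-1-yl)-2H-chromen-6-yl]-3-[2,4,6-tris(methoxymethoxy)phenyl]prop-2-enal
Conditions: Mo(CO)6 (1 equiv), MeCN/H2O, 80 °C
Reagents that add atoms: none
Why: Reductive N–O cleavage of the isoxazole by zerovalent molybdenum (coordination at nitrogen, insertion into N–O, protonation by water) should leave alkenes and acetals untouched and give the Z vinylogous formamide, the unmasked 1,3-dicarbonyl unit.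

Step 14
Reactants: 23 (2Z)-3-amino-2-[8-(methoxymethoxy)-2,2-dimethyl-7-(3-methylbut-2-en-1-yl)-2H-chromen-6-yl]-3-[2,4,6-tris(methoxymethoxy)phenyl]prop-2-enal
Product: 26 5,7-dihydroxy-3-[8-hydroxy-2,2-dimethyl-7-(3-methylbut-2-en-1-yl)-2H-chromen-6-yl]-4H-chromen-4-one, via keto aldehyde 24 (not isolated), via 2-hydroxyisoflavanone 25 (not isolated)
Conditions: 3 M aqueous HCl, MeOH, 50 °C, monitored and stopped at full conversion
Reagents that add atoms: water, O
Why: Acid cleaves the four MOM acetals (methanol traps the formaldehyde as dimethoxymethane) and hydrolyses the vinylogous amide to the 1,3-dicarbonyl compound 24, whereupon an ortho hydroxyl of the symmetric ring A adds to the aldehyde carbon (6-exo-trig hemiacetal 25, forming O1–C2) and dehydration should give the chromone, the classical end game of deoxybenzoin-type isoflavone syntheses.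

**Compound list**

1 | 3,4-dihydroxybenzaldehyde | O=Cc1ccc(O)c(O)c1 | starting material
2 | 3-chloro-3-methylbut-1-yne | C#CC(C)(C)Cl | starting material
3 | 3-hydroxy-4-[(2-methylbut-3-yn-2-yl)oxy]benzaldehyde | O=Cc1ccc(OC(C)(C)C#C)c(O)c1 | intermediate
4 | 3,4-dihydroxy-5-(3-methylbuta-1,2-dien-1-yl)benzaldehyde (not isolated) | O=Cc1cc(O)c(O)c(C=C=C(C)C)c1 | intermediate
5 | 8-hydroxy-2,2-dimethyl-2H-chromene-6-carbaldehyde | O=Cc1cc(O)c2OC(C)(C)C=Cc2c1 | intermediate
6 | 2,2-dimethyl-8-[(2-methylbut-3-yn-2-yl)oxy]-2H-chromene-6-carbaldehyde | O=Cc1cc(OC(C)(C)C#C)c2OC(C)(C)C=Cc2c1 | intermediate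
7 | 2,2-dimethyl-8-[(2-methylbut-3-en-2-yl)oxy]-2H-chromene-6-carbaldehyde | O=Cc1cc(OC(C)(C)C=C)c2OC(C)(C)C=Cc2c1 | intermediate
8 | 8-hydroxy-2,2-dimethyl-7-(3-methylbut-2-en-1-yl)-2H-chromene-6-carbaldehyde | O=Cc1cc2C=CC(C)(C)Oc2c(O)c1CC=C(C)C | intermediate
9 | 8-(methoxymethoxy)-2,2-dimethyl-7-(3-methylbut-2-en-1-yl)-2H-chromene-6-carbaldehyde | O=Cc1cc2C=CC(C)(C)Oc2c(OCOC)c1CC=C(C)C | intermediate
10 | morpholine | C1COCCN1 | starting material
11 | paraformaldehyde (formaldehyde unit) | C=O | starting material
12 | diphenylphosphine oxide | O=[PH](c1ccccc1)c1ccccc1 | starting material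
13 | 4-[(diphenylphosphoryl)methyl]morpholine | O=P(CN1CCOCC1)(c1ccccc1)c1ccccc1 | intermediate
14 | 2-(diphenylphosphoryl)-1-[8-(methoxymethoxy)-2,2-dimethyl-7-(3-methylbut-2-en-1-yl)-2H-chromen-6-yl]-2-(morpholin-4-yl)ethan-1-ol (metal alkoxide in the flask, racemic diastereomer mixture, not isolated) | OC(c1cc2C=CC(C)(C)Oc2c(OCOC)c1CC=C(C)C)C(N1CCOCC1)P(=O)(c1ccccc1)c1ccccc1 | intermediate
15 | 4-{(E)-2-[8-(methoxymethoxy)-2,2-dimethyl-7-(3-methylbut-2-en-1-yl)-2H-chromen-6-yl]ethenyl}morpholine | C1COCCN1/C=C/c1cc2C=CC(C)(C)Oc2c(OCOC)c1CC=C(C)C | intermediate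
16 | 2,4,6-trihydroxybenzaldehyde | O=Cc1c(O)cc(O)cc1O | starting material
17 | 2,4,6-tris(methoxymethoxy)benzaldehyde | O=Cc1c(OCOC)cc(OCOC)cc1OCOC | intermediate
18 | (E)-2,4,6-tris(methoxymethoxy)benzaldehyde oxime | O/N=C/c1c(OCOC)cc(OCOC)cc1OCOC | intermediate
19 | (Z)-N-hydroxy-2,4,6-tris(methoxymethoxy)benzenecarboximidoyl chloride (not isolated) | O/N=C(\Cl)c1c(OCOC)cc(OCOC)cc1OCOC | intermediate
20 | 2,4,6-tris(methoxymethoxy)benzonitrile oxide | [O-][N+]#Cc1c(OCOC)cc(OCOC)cc1OCOC | intermediate
21 | trans-4-[8-(methoxymethoxy)-2,2-dimethyl-7-(3-methylbut-2-en-1-yl)-2H-chromen-6-yl]-5-(morpholin-4-yl)-3-[2,4,6-tris(methoxymethoxy)phenyl]-4,5-dihydro-1,2-oxazole (racemic, one enantiomer drawn, not isolated) | COCOc1cc(OCOC)c(C2=NO[C@H](N3CCOCC3)[C@H]2c2cc3C=CC(C)(C)Oc3c(OCOC)c2CC=C(C)C)c(OCOC)c1 | intermediate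
22 | 4-[8-(methoxymethoxy)-2,2-dimethyl-7-(3-methylbut-2-en-1-yl)-2H-chromen-6-yl]-3-[2,4,6-tris(methoxymethoxy)phenyl]-1,2-oxazole | COCOc1cc(OCOC)c(-c2nocc2-c2cc3C=CC(C)(C)Oc3c(OCOC)c2CC=C(C)C)c(OCOC)c1 | intermediate
23 | (2Z)-3-amino-2-[8-(methoxymethoxy)-2,2-dimethyl-7-(3-methylbut-2-en-1-yl)-2H-chromen-6-yl]-3-[2,4,6-tris(methoxymethoxy)phenyl]prop-2-enal | N/C(c1c(OCOC)cc(OCOC)cc1OCOC)=C(\C=O)c1cc2C=CC(C)(C)Oc2c(OCOC)c1CC=C(C)C | intermediate
24 | 2-[8-hydroxy-2,2-dimethyl-7-(3-methylbut-2-en-1-yl)-2H-chromen-6-yl]-3-oxo-3-(2,4,6-trihydroxyphenyl)propanal (configurationally labile, not isolated) | O=CC(C(=O)c1c(O)cc(O)cc1O)c1cc2C=CC(C)(C)Oc2c(O)c1CC=C(C)C | intermediate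
25 | 2,5,7-trihydroxy-3-[8-hydroxy-2,2-dimethyl-7-(3-methylbut-2-en-1-yl)-2H-chromen-6-yl]-2,3-dihydro-4H-chromen-4-one (racemic diastereomer mixture, not isolated) | OC1Oc2cc(O)cc(O)c2C(=O)C1c1cc2C=CC(C)(C)Oc2c(O)c1CC=C(C)C | intermediate
26 | 5,7-dihydroxy-3-[8-hydroxy-2,2-dimethyl-7-(3-methylbut-2-en-1-yl)-2H-chromen-6-yl]-4H-chromen-4-one | CC(C)=CCc1c(-c2coc3cc(O)cc(O)c3c2=O)cc2c(c1O)OC(C)(C)C=C2 | target

**Step count**

Total step count: 14.
Longest linear sequence: 10 steps (steps 1–6, 8, 12, 13, 14).

**Steps most likely to fail**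

Step 12. The new C–C bond joins a di-ortho-substituted nitrile carbon to an enamine carbon that carries an ortho-prenylated aryl group, so the cycloaddition may be slow. Hydrolysis of the enamine, thermal isomerisation of the dipole to the isocyanate, or addition of liberated morpholine to the dipole could then take over. The fallback gives up the cycloaddition and builds the same C3–C4 bond by carbonyl addition. It sets out from 15 and returns at 26. Enamine 15 is hydrolysed in AcOH/NaOAc buffer (aqueous THF, rt) to [8-(methoxymethoxy)-2,2-dimethyl-7-(3-methylbut-2-en-1-yl)-2H-chromen-6-yl]acetaldehyde F1. 1,3,5-Tris(methoxymethoxy)benzene F2 is made from phloroglucinol (NaH, MOMCl, DMF), lithiated between two OMOM groups (n-BuLi, THF, 0 °C) and transmetalated with anhydrous CeCl3 at −78 °C to suppress enolisation of the aldehyde. Addition to F1 should give the carbinol F3. Oxidation with Dess–Martin periodinane and NaHCO3 in CH2Cl2 should give the deoxybenzoin F4. Condensation with N,N-dimethylformamide dimethyl acetal (toluene, 90 °C) should give the dimethylamino enaminone F5. Under the conditions of step 14, F5 should lose dimethylamine and the acetals and close ring C through 24 and 25 to 26.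

Step 14. At 50 °C in 3 M acid, the freed 8-hydroxyl of ring B may add to the protonated prenyl alkene (chroman formation), the chromene may hydrate, or formaldehyde may attack ring A before ring closure is complete. The fallback separates deprotection from ring closure. It sets out from 23 and returns at 26. The aryl MOM ethers are removed under non-protic conditions (TMSOTf, 2,2'-bipyridyl, CH2Cl2, 0 °C → rt, then water) to give the free tetraphenol enaminone F6. Warming F6 in AcOH/NaOAc buffer (aqueous THF, 40 °C) should hydrolyse the vinylogous amide and close ring C through 24 and 25 to 26 at a pH at which the prenyl and chromene alkenes are not protonated.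

Step 5. The tertiary allyl ether may fragment by heterolysis to phenol 5 and isoprene, or the allyl unit may travel by a second [3,3] shift to C5 and arrive there as a 1,1-dimethylallyl group. The fallback installs the prenyl group by directed metalation. It sets out from 5 and returns at 9, so steps 3–6 are bypassed. Phenol 5 is protected (NaH, MOMCl, DMF) as 8-(methoxymethoxy)-2,2-dimethyl-2H-chromene-6-carbaldehyde F7. Lithium N,N,N'-trimethylethylenediamide (THF, −20 °C) converts the aldehyde in the flask into the α-amino alkoxide F8. n-BuLi then lithiates C7, the position flanked by both directing groups. Transmetalation with CuBr·SMe2 and addition of 1-bromo-3-methylbut-2-ene should give the prenylated α-amino alkoxide F9. Aqueous NH4Cl work-up releases the diamine and gives 9.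

**Further compounds**

F1 | step 12 | [8-(methoxymethoxy)-2,2-dimethyl-7-(3-methylbut-2-en-1-yl)-2H-chromen-6-yl]acetaldehyde | O=CCc1cc2C=CC(C)(C)Oc2c(OCOC)c1CC=C(C)C
F2 | step 12 | 1,3,5-tris(methoxymethoxy)benzene | COCOc1cc(OCOC)cc(OCOC)c1
F3 | step 12 | 2-[8-(methoxymethoxy)-2,2-dimethyl-7-(3-methylbut-2-en-1-yl)-2H-chromen-6-yl]-1-[2,4,6-tris(methoxymethoxy)phenyl]ethan-1-ol (racemic) | OC(Cc1cc2C=CC(C)(C)Oc2c(OCOC)c1CC=C(C)C)c1c(OCOC)cc(OCOC)cc1OCOC
F4 | step 12 | 2-[8-(methoxymethoxy)-2,2-dimethyl-7-(3-methylbut-2-en-1-yl)-2H-chromen-6-yl]-1-[2,4,6-tris(methoxymethoxy)phenyl]ethan-1-one | O=C(Cc1cc2C=CC(C)(C)Oc2c(OCOC)c1CC=C(C)C)c1c(OCOC)cc(OCOC)cc1OCOC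
F5 | step 12 | (2E)-3-(dimethylamino)-2-[8-(methoxymethoxy)-2,2-dimethyl-7-(3-methylbut-2-en-1-yl)-2H-chromen-6-yl]-1-[2,4,6-tris(methoxymethoxy)phenyl]prop-2-en-1-one | CN(C)/C=C(/C(=O)c1c(OCOC)cc(OCOC)cc1OCOC)c1cc2C=CC(C)(C)Oc2c(OCOC)c1CC=C(C)C
F6 | step 14 | (2Z)-3-amino-2-[8-hydroxy-2,2-dimethyl-7-(3-methylbut-2-en-1-yl)-2H-chromen-6-yl]-3-(2,4,6-trihydroxyphenyl)prop-2-enal | N/C(c1c(O)cc(O)cc1O)=C(\C=O)c1cc2C=CC(C)(C)Oc2c(O)c1CC=C(C)C
F7 | step 5 | 8-(methoxymethoxy)-2,2-dimethyl-2H-chromene-6-carbaldehyde | O=Cc1cc(OCOC)c2OC(C)(C)C=Cc2c1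
F8 | step 5 | {[2-(dimethylamino)ethyl](methyl)amino}[8-(methoxymethoxy)-2,2-dimethyl-2H-chromen-6-yl]methanol (lithium alkoxide in the flask, racemic) | OC(N(C)CCN(C)C)c1cc(OCOC)c2OC(C)(C)C=Cc2c1
F9 | step 5 | {[2-(dimethylamino)ethyl](methyl)amino}[8-(methoxymethoxy)-2,2-dimethyl-7-(3-methylbut-2-en-1-yl)-2H-chromen-6-yl]methanol (lithium alkoxide in the flask, racemic) | OC(N(C)CCN(C)C)c1cc2C=CC(C)(C)Oc2c(OCOC)c1CC=C(C)C
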